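**Plan**
Numbering (germacrane): ring C1–C10; C6 = lactone O–CH, C7 = ring-fusion CH, C8 = acyloxy CH; C11/C12/C13 = lactone α-carbon/carbonyl/methylene; C14 = formyl C on C10; C15 = hydroxymethyl C on C4.
Cuts: the lactone C–O(alkyl) bond O–C6 (last ring bond), C6–C7 (ten-membered ring), the C7=C11/C13–Br unit (Morita–Baylis–Hillman, then allylic bromide), C1=C10 (aldol condensation onto a lactone) and C3–C4 (carbomagnesiation of an alkyne).
Forward: but-2-yne-1,4-diol gives the C4=C5 unit (C1–C6, C15); it is joined at C1=C10 to a butyrolactone from the D-glutamic acid series (C7–C10, C14); the bromomethyl acrylate is built at C7; CrCl2 closes the ten-membered carbocycle at C6–C7 (isolated as the trans-fused lactone); the γ-lactone is opened and re-closed at O–C6; end-game at O8, C14, C15.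
Stereochemistry: C8 from (R)-5-(hydroxymethyl)dihydrofuran-2(3H)-one; C7 and C6 from the chromium step (C6/C7 anti, 1,2-induction by C8); C6 is then inverted, which gives the cis ring fusion; both in-ring cis olefins come from an anti-carbomagnesiation and an E-selective aldol condensation.
Enabling feature: C6 is a secondary allylic carbinol carbon (next to C4=C5) of the ten-membered ring, γ to the carboxyl carbon C12. Closures onto a planar C6 would put O6 anti to C8 (trans fusion), so the cis-fused five-membered lactone is made by carboxylate displacement at C6 with inversion.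

Key step: step 18

Remark: the target is taken as drawn (both ring olefins in-ring cis, E by CIP; cis-fused lactone; 6R,7S,8R). Abbreviations in names: TES = triethylsilyl, TBS = tert-butyldimethylsilyl, TBDPS = tert-butyldiphenylsilyl, PMB = 4-methoxybenzyl.

Step 1
Reactants: 1 (R)-5-(hydroxymethyl)dihydrofuran-2(3H)-one
Product: 2 (R)-5-(TESOCH2)dihydrofuran-2(3H)-one
Conditions: Et3SiCl, imidazole, CH2Cl2, 0 °C
Reagents that add atoms: chlorotriethylsilane, CC[Si](CC)(CC)Cl
Why: Silyl ether formation masks the future C7 oxygen with the most acid-labile silyl group of the route and leaves the C8 stereocenter untouched.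

Step 2
Reactants: 3 but-2-yne-1,4-diol
Product: 4 4-(TBSO)but-2-yn-1-ol
Conditions: NaH (1.0 equiv), THF, 0 °C → rt; then tBuMe2SiCl (1.0 equiv)
Reagents that add atoms: tert-butyldimethylsilyl chloride, CC(C)(C)[Si](C)(C)Cl
Why: Monosilylation of a symmetrical diol through its sparingly soluble monosodium alkoxide should leave one free hydroxyl (future O15) as the directing group for step 3.

Step 3
Reactants: 4 4-(TBSO)but-2-yn-1-ol; 5 allylmagnesium bromide (CH2=CHCH2MgBr)
Product: 6 (E)-2-allyl-4-(TBSO)but-2-en-1-ol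
Conditions: 5 (3 equiv), Et2O, 0 °C → reflux; then H2O
Reagents that add atoms: none
Why: Hydroxyl-directed anti-carbomagnesiation of a propargylic alcohol puts allyl on the alkyne carbon next to the magnesium alkoxide and magnesium on the distal carbon within a five-membered chelate, so that after protonation the allyl group (C3) and the CH2OTBS arm (C6) are cis, which is the in-ring cis C4=C5 geometry; the silyl ether is no leaving group, so SN2′ allene formation is not expected.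

Step 4
Reactants: 6 (E)-2-allyl-4-(TBSO)but-2-en-1-ol
Product: 7 (2E)-1-(TBSO)-3-(PMBOCH2)hexa-2,5-diene
Conditions: NaH, 4-MeOC6H4CH2Cl, Bu4NI (cat.), THF/DMF, 0 °C → rt
Reagents that add atoms: 4-methoxybenzyl chloride, COc1ccc(CCl)cc1
Why: Williamson ether synthesis puts the oxidatively removable PMB group on O15, the hydroxyl that is unmasked last.

Step 5
Reactants: 7 (2E)-1-(TBSO)-3-(PMBOCH2)hexa-2,5-diene
Product: 9 (4E)-6-(TBSO)-4-(PMBOCH2)hex-4-en-1-ol, via alkylborane 8 (not isolated)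
Conditions: 9-BBN, THF, 0 °C → rt; then NaOH, H2O2, H2O, 0 °C
Reagents that add atoms: hydrogen peroxide, OO
Why: Anti-Markovnikov hydroboration–oxidation with the bulky borane should take only the monosubstituted olefin and leave the trisubstituted C4=C5 olefin untouched.

Step 6
Reactants: 9 (4E)-6-(TBSO)-4-(PMBOCH2)hex-4-en-1-ol
Product: 10 (4E)-6-(TBSO)-4-(PMBOCH2)hex-4-enal
Conditions: Dess–Martin periodinane, pyridine, CH2Cl2, 0 °C → rt
Reagents that add atoms: none
Why: Dess–Martin oxidation of the primary alcohol gives the C1 aldehyde under buffered conditions that spare the silyl and PMB ethers.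

Step 7
Reactants: 2 (R)-5-(TESOCH2)dihydrofuran-2(3H)-one; 10 (4E)-6-(TBSO)-4-(PMBOCH2)hex-4-enal
Product: 13 (3E,5R)-3-[(4E)-6-(TBSO)-4-(PMBOCH2)hex-4-en-1-ylidene]-5-(TESOCH2)dihydrofuran-2(3H)-one, via aldol adduct 11 (not isolated), via aldol mesylate 12 (not isolated)
Conditions: iPr2NLi, THF, −78 °C, 2; then 10, −78 °C; H2O; crude: MeSO2Cl, Et3N, CH2Cl2, 0 °C; then DBU, rt
Reagents that add atoms: none
Why: Lactone-enolate aldol addition and E1cB elimination of the mesylate (aldol condensation) should give the thermodynamically preferred (E)-α-alkylidene lactone, in which C2 is cis to C9 and trans to the C14 carbonyl (the in-ring cis C1=C10 geometry); C8 is not enolisable and keeps its configuration.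

Step 8
Reactants: 13 (3E,5R)-3-[(4E)-6-(TBSO)-4-(PMBOCH2)hex-4-en-1-ylidene]-5-(TESOCH2)dihydrofuran-2(3H)-one
Product: 14 (2R,4E,8E)-10-(TBSO)-4-(hydroxymethyl)-8-(PMBOCH2)-1-(TESO)deca-4,8-dien-2-ol
Conditions: iBu2AlH (4.5 equiv), CH2Cl2, −78 → 0 °C; aq. potassium sodium tartrate
Reagents that add atoms: none
Why: Complete 1,2-reduction of the α-alkylidene lactone (through the lactol) frees O8 and turns C14 into a primary allylic alcohol without change of olefin geometry.

Step 9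
Reactants: 14 (2R,4E,8E)-10-(TBSO)-4-(hydroxymethyl)-8-(PMBOCH2)-1-(TESO)deca-4,8-dien-2-ol
Product: 15 (2R,4E,8E)-10-(TBSO)-4-(TBDPSOCH2)-8-(PMBOCH2)-1-(TESO)deca-4,8-dien-2-ol
Conditions: tBuPh2SiCl (1.05 equiv), imidazole, CH2Cl2, 0 °C
Reagents that add atoms: tert-butyl(chloro)diphenylsilane, CC(C)(C)[Si](Cl)(c1ccccc1)c1ccccc1
Why: The bulky silyl chloride should take the primary allylic hydroxyl (O14) and leave the secondary C8 hydroxyl free.

Step 10
Reactants: 15 (2R,4E,8E)-10-(TBSO)-4-(TBDPSOCH2)-8-(PMBOCH2)-1-(TESO)deca-4,8-dien-2-ol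
Product: 16 (2R,4E,8E)-2,10-bis(TBSO)-4-(TBDPSOCH2)-8-(PMBOCH2)-1-(TESO)deca-4,8-diene
Conditions: tBuMe2SiOTf, 2,6-lutidine, CH2Cl2, −78 °C
Reagents that add atoms: tert-butyldimethylsilyl trifluoromethanesulfonate, CC(C)(C)[Si](C)(C)OS(=O)(=O)C(F)(F)F
Why: Silylation of the secondary alcohol gives O8 a poor leaving group, so that the later allylchromium species cannot lose it by 1,4-elimination.

Step 11
Reactants: 16 (2R,4E,8E)-2,10-bis(TBSO)-4-(TBDPSOCH2)-8-(PMBOCH2)-1-(TESO)deca-4,8-diene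
Product: 17 (2R,4E,8E)-2,10-bis(TBSO)-4-(TBDPSOCH2)-8-(PMBOCH2)deca-4,8-dien-1-ol
Conditions: PPTS (0.2 equiv), MeOH/CH2Cl2 (1:1), 0 °C
Reagents that add atoms: none
Why: Acid-catalysed methanolysis should remove the primary TES ether well before the primary TBS, secondary TBS and TBDPS ethers react.

Step 12
Reactants: 17 (2R,4E,8E)-2,10-bis(TBSO)-4-(TBDPSOCH2)-8-(PMBOCH2)deca-4,8-dien-1-ol
Product: 18 (2R,4E,8E)-2,10-bis(TBSO)-4-(TBDPSOCH2)-8-(PMBOCH2)deca-4,8-dienal
Conditions: Dess–Martin periodinane, pyridine, CH2Cl2, 0 °C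
Reagents that add atoms: none
Why: Buffered Dess–Martin oxidation gives the α-silyloxy aldehyde (C7) without epimerisation at C8; it is used at once.

Step 13
Reactants: 18 (2R,4E,8E)-2,10-bis(TBSO)-4-(TBDPSOCH2)-8-(PMBOCH2)deca-4,8-dienal; 19 methyl acrylate
Product: 20 methyl (4R,6E,10E)-4,12-bis(TBSO)-6-(TBDPSOCH2)-3-hydroxy-10-(PMBOCH2)-2-methylidenedodeca-6,10-dienoate (both C3 epimers)
Conditions: 19 (15 equiv, neat), DABCO (1.0 equiv), rt
Reagents that add atoms: none
Why: Morita–Baylis–Hillman reaction of the activated α-oxygenated aldehyde attaches C11–C13; the new carbinol center (C7) need not be controlled because it becomes sp2 in step 14.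

Step 14
Reactants: 20 methyl (4R,6E,10E)-4,12-bis(TBSO)-6-(TBDPSOCH2)-3-hydroxy-10-(PMBOCH2)-2-methylidenedodeca-6,10-dienoate
Product: 21 methyl (2Z,4R,6E,10E)-2-(bromomethyl)-4,12-bis(TBSO)-6-(TBDPSOCH2)-10-(PMBOCH2)dodeca-2,6,10-trienoate
Conditions: NBS, Me2S, CH2Cl2, 0 °C → rt
Reagents that add atoms: N-bromosuccinimide, O=C1CCC(=O)N1Br
Why: The sulfonium salt from NBS and Me2S activates the allylic hydroxyl (Corey–Kim-type activation) and bromide enters at the methylene terminus (SN2′), which creates the C7=C11 olefin as the thermodynamically preferred (Z)-2-(bromomethyl)-2-enoate.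

Step 15
Reactants: 21 methyl (2Z,4R,6E,10E)-2-(bromomethyl)-4,12-bis(TBSO)-6-(TBDPSOCH2)-10-(PMBOCH2)dodeca-2,6,10-trienoate
Product: 22 methyl (2Z,4R,6E,10E)-2-(bromomethyl)-4-(TBSO)-6-(TBDPSOCH2)-12-hydroxy-10-(PMBOCH2)dodeca-2,6,10-trienoate
Conditions: HF·pyridine, pyridine, THF, 0 °C
Reagents that add atoms: none
Why: Buffered fluoride should cleave the primary allylic TBS ether (O6) faster than the secondary TBS and the TBDPS ether, and it does not displace the allylic bromide.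

Step 16
Reactants: 22 methyl (2Z,4R,6E,10E)-2-(bromomethyl)-4-(TBSO)-6-(TBDPSOCH2)-12-hydroxy-10-(PMBOCH2)dodeca-2,6,10-trienoate
Product: 23 methyl (2Z,4R,6E,10E)-2-(bromomethyl)-4-(TBSO)-6-(TBDPSOCH2)-10-(PMBOCH2)-12-oxododeca-2,6,10-trienoate
Conditions: MnO2 (20 equiv), CH2Cl2, rt
Reagents that add atoms: none
Why: MnO2 oxidises only the primary allylic alcohol and keeps the olefin geometry, so the C6 formyl group stays cis to the C3 chain as the ring closure needs.

Step 17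
Reactants: 23 methyl (2Z,4R,6E,10E)-2-(bromomethyl)-4-(TBSO)-6-(TBDPSOCH2)-10-(PMBOCH2)-12-oxododeca-2,6,10-trienoate
Product: 25 (1(10)E,4E,6S,7R,8R)-8-(TBSO)-14-(TBDPSO)-15-(PMBO)germacra-1(10),4,11(13)-trien-12,6-olide (trans-fused lactone), via hydroxy ester 24 (not isolated)
Conditions: CrCl2 (8 equiv), THF, 25 °C, slow addition of 23 (final concentration 2 mM); H2O; crude: TsOH·H2O (5 mol %), CH2Cl2, 0 °C → rt
Reagents that add atoms: none
Why: Intramolecular Nozaki–Hiyama–Kishi (Barbier-type) 2-(alkoxycarbonyl)allylation: the allylchromium species (trivalent chromium) adds through its γ-carbon C7 to the C6 aldehyde in a chair transition state with both ring arms pseudo-equatorial, which should give the 6,7-anti carbinol as is usual for chromium; H8 eclipses the enoate plane (allylic strain with CO2Me) and the aldehyde enters anti to the C8–O bond with C9 gauche to the new bond (the sense known from alkylation of β-oxygenated enolates), which sets C7 with C11 trans to O8; the C6 oxygen then closes onto the ester to the trans-fused lactone.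

Step 18
Reactants: 25 (1(10)E,4E,6S,7R,8R)-8-(TBSO)-14-(TBDPSO)-15-(PMBO)germacra-1(10),4,11(13)-trien-12,6-olide (trans-fused lactone)
Product: 27 (1(10)E,4E,6R,7R,8R)-8-(TBSO)-14-(TBDPSO)-15-(PMBO)germacra-1(10),4,11(13)-trien-12,6-olide (cis-fused lactone), via seco acid 26 (not isolated)
Conditions: LiOH·H2O (3 equiv), THF/H2O (3:1), 0 °C → rt; 0.5 M HCl to pH 4 at 0 °C, EtOAc; then PPh3 (2.5 equiv), DIAD (2.5 equiv), toluene (5 mM), −20 → 0 °C, slow addition of 26
Reagents that add atoms: lithium hydroxide, [Li+].[OH-]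
Why: Saponification opens 25 at the acyl C–O bond to the seco acid 26; the C6 carbinol oxygen is then activated as an alkoxyphosphonium ion by the PPh3/DIAD betaine and displaced by the carboxylate in an SN2 substitution, so the ring is re-closed at the alkyl C–O bond (closest known reaction type: Mitsunobu lactonization of a γ-hydroxy acid with hydroxyl-group activation). The five-membered ring (O, C12, C11, C7, C6) closes in the 5-exo-tet mode. C6 is the only stereocenter formed: it is controlled by inversion of the (6S) carbinol set in step 17, which turns the 6,7-trans into the 6,7-cis ring fusion (O6 and C11 on the same face), while C7 and C8 are untouched. The step needs SN2 at C6 to win over SN2′ attack at C4, over ionisation of the allylic oxyphosphonium ion, and over closure at the acyl carbon with retention (acid-induced relactonization or acyloxyphosphonium formation). The γ-relationship of C12 and C6 (five-membered transition state, against seven-membered for attack at C4), the antiperiplanar placement of the C7–C11 and C6–O bonds that the ring can reach with C5 and C8 gauche, the cold near-neutral handling of 26 and its slow addition to the preformed betaine should secure this.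

Step 19
Reactants: 27 (1(10)E,4E,6R,7R,8R)-8-(TBSO)-14-(TBDPSO)-15-(PMBO)germacra-1(10),4,11(13)-trien-12,6-olide (cis-fused lactone)
Product: 28 (1(10)E,4E,6R,7S,8R)-14-(TBDPSO)-8-hydroxy-15-(PMBO)germacra-1(10),4,11(13)-trien-12,6-olide
Conditions: HF (48 % aq.), MeCN, 0 °C
Reagents that add atoms: none
Why: Aqueous HF in MeCN should remove the secondary TBS ether while the more acid-stable primary TBDPS ether, the PMB ether and the lactone survive.

Step 20
Reactants: 28 (1(10)E,4E,6R,7S,8R)-14-(TBDPSO)-8-hydroxy-15-(PMBO)germacra-1(10),4,11(13)-trien-12,6-olide; 29 3-methylbutanoic anhydride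
Product: 30 (1(10)E,4E,6R,7S,8R)-14-(TBDPSO)-8-(3-methylbutanoyloxy)-15-(PMBO)germacra-1(10),4,11(13)-trien-12,6-olide
Conditions: 29, DMAP (cat.), Et3N, CH2Cl2, 0 °C → rt
Reagents that add atoms: none
Why: DMAP-catalysed acylation (Steglich-type) esterifies the only free hydroxyl with retention at C8 and should be faster than migration of the lactone to O8.

Step 21
Reactants: 30 (1(10)E,4E,6R,7S,8R)-14-(TBDPSO)-8-(3-methylbutanoyloxy)-15-(PMBO)germacra-1(10),4,11(13)-trien-12,6-olide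
Product: 31 (1(10)E,4E,6R,7S,8R)-14-hydroxy-8-(3-methylbutanoyloxy)-15-(PMBO)germacra-1(10),4,11(13)-trien-12,6-olide
Conditions: HF·pyridine, THF, rt
Reagents that add atoms: none
Why: Fluoride-mediated desilylation removes the last silyl ether; the ester, the lactone and the PMB ether are stable to HF·pyridine.

Step 22
Reactants: 31 (1(10)E,4E,6R,7S,8R)-14-hydroxy-8-(3-methylbutanoyloxy)-15-(PMBO)germacra-1(10),4,11(13)-trien-12,6-olide
Product: 32 (1(10)E,4E,6R,7S,8R)-8-(3-methylbutanoyloxy)-14-oxo-15-(PMBO)germacra-1(10),4,11(13)-trien-12,6-olide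
Conditions: MnO2 (20 equiv), CH2Cl2, rt
Reagents that add atoms: none
Why: MnO2 oxidation of the primary allylic alcohol gives the C14 enal with retention of the C1=C10 geometry; O15 is still protected, so no second allylic alcohol competes.

Step 23
Reactants: 32 (1(10)E,4E,6R,7S,8R)-8-(3-methylbutanoyloxy)-14-oxo-15-(PMBO)germacra-1(10),4,11(13)-trien-12,6-olide
Product: 33 (1(10)E,4E,6R,7S,8R)-15-hydroxy-8-(3-methylbutanoyloxy)-14-oxogermacra-1(10),4,11(13)-trien-12,6-olide (target)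
Conditions: DDQ (1.3 equiv), CH2Cl2/pH 7 buffer (10:1), 0 °C
Reagents that add atoms: none
Why: Oxidative cleavage of the PMB ether by DDQ (hydride abstraction to the benzylic oxocarbenium ion, then hydrolysis) frees O15; a small excess in buffered medium at 0 °C should avoid over-oxidation of the new allylic alcohol.

**Compound list**
1 | (R)-5-(hydroxymethyl)dihydrofuran-2(3H)-one | O=C1CC[C@H](CO)O1 | starting material
2 | (R)-5-(TESOCH2)dihydrofuran-2(3H)-one | O=C1CC[C@H](CO[Si](CC)(CC)CC)O1 | intermediate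
3 | but-2-yne-1,4-diol | OCC#CCO | starting material
4 | 4-(TBSO)but-2-yn-1-ol | OCC#CCO[Si](C)(C)C(C)(C)C | intermediate
5 | allylmagnesium bromide | C=CC[Mg]Br | starting material
6 | (E)-2-allyl-4-(TBSO)but-2-en-1-ol | OC/C(CC=C)=C/CO[Si](C)(C)C(C)(C)C | intermediate
7 | (2E)-1-(TBSO)-3-(PMBOCH2)hexa-2,5-diene | COc1ccc(COC/C(CC=C)=C/CO[Si](C)(C)C(C)(C)C)cc1 | intermediate
8 | B-[(4E)-6-(TBSO)-4-(PMBOCH2)hex-4-en-1-yl]-9-borabicyclo[3.3.1]nonane | COc1ccc(COC/C(CCCB2C3CCCC2CCC3)=C/CO[Si](C)(C)C(C)(C)C)cc1 | intermediate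
9 | (4E)-6-(TBSO)-4-(PMBOCH2)hex-4-en-1-ol | COc1ccc(COC/C(CCCO)=C/CO[Si](C)(C)C(C)(C)C)cc1 | intermediate
10 | (4E)-6-(TBSO)-4-(PMBOCH2)hex-4-enal | COc1ccc(COC/C(CCC=O)=C/CO[Si](C)(C)C(C)(C)C)cc1 | intermediate
11 | (5R)-3-[(4E)-6-(TBSO)-1-hydroxy-4-(PMBOCH2)hex-4-en-1-yl]-5-(TESOCH2)dihydrofuran-2(3H)-one (mixture at C3 and the carbinol carbon) | COc1ccc(COC/C(CCC(O)C2C(=O)O[C@@H](CO[Si](CC)(CC)CC)C2)=C/CO[Si](C)(C)C(C)(C)C)cc1 | intermediate
12 | methanesulfonate of 11 | COc1ccc(COC/C(CCC(OS(C)(=O)=O)C2C(=O)O[C@@H](CO[Si](CC)(CC)CC)C2)=C/CO[Si](C)(C)C(C)(C)C)cc1 | intermediate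
13 | (3E,5R)-3-[(4E)-6-(TBSO)-4-(PMBOCH2)hex-4-en-1-ylidene]-5-(TESOCH2)dihydrofuran-2(3H)-one | COc1ccc(COC/C(CC/C=C2/C(=O)O[C@@H](CO[Si](CC)(CC)CC)C2)=C/CO[Si](C)(C)C(C)(C)C)cc1 | intermediate
14 | (2R,4E,8E)-10-(TBSO)-4-(hydroxymethyl)-8-(PMBOCH2)-1-(TESO)deca-4,8-dien-2-ol | COc1ccc(COC/C(CC/C=C(/CO)C[C@@H](O)CO[Si](CC)(CC)CC)=C/CO[Si](C)(C)C(C)(C)C)cc1 | intermediate
15 | (2R,4E,8E)-10-(TBSO)-4-(TBDPSOCH2)-8-(PMBOCH2)-1-(TESO)deca-4,8-dien-2-ol | COc1ccc(COC/C(CC/C=C(/CO[Si](c2ccccc2)(c2ccccc2)C(C)(C)C)C[C@@H](O)CO[Si](CC)(CC)CC)=C/CO[Si](C)(C)C(C)(C)C)cc1 | intermediate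
16 | (2R,4E,8E)-2,10-bis(TBSO)-4-(TBDPSOCH2)-8-(PMBOCH2)-1-(TESO)deca-4,8-diene | COc1ccc(COC/C(CC/C=C(/CO[Si](c2ccccc2)(c2ccccc2)C(C)(C)C)C[C@@H](O[Si](C)(C)C(C)(C)C)CO[Si](CC)(CC)CC)=C/CO[Si](C)(C)C(C)(C)C)cc1 | intermediate
17 | (2R,4E,8E)-2,10-bis(TBSO)-4-(TBDPSOCH2)-8-(PMBOCH2)deca-4,8-dien-1-ol | COc1ccc(COC/C(CC/C=C(/CO[Si](c2ccccc2)(c2ccccc2)C(C)(C)C)C[C@@H](O[Si](C)(C)C(C)(C)C)CO)=C/CO[Si](C)(C)C(C)(C)C)cc1 | intermediate
18 | (2R,4E,8E)-2,10-bis(TBSO)-4-(TBDPSOCH2)-8-(PMBOCH2)deca-4,8-dienal | COc1ccc(COC/C(CC/C=C(/CO[Si](c2ccccc2)(c2ccccc2)C(C)(C)C)C[C@@H](O[Si](C)(C)C(C)(C)C)C=O)=C/CO[Si](C)(C)C(C)(C)C)cc1 | intermediate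
19 | methyl acrylate | C=CC(=O)OC | starting material
20 | methyl (4R,6E,10E)-4,12-bis(TBSO)-6-(TBDPSOCH2)-3-hydroxy-10-(PMBOCH2)-2-methylidenedodeca-6,10-dienoate (both C3 epimers) | COc1ccc(COC/C(CC/C=C(/CO[Si](c2ccccc2)(c2ccccc2)C(C)(C)C)C[C@@H](O[Si](C)(C)C(C)(C)C)C(O)C(=C)C(=O)OC)=C/CO[Si](C)(C)C(C)(C)C)cc1 | intermediate
21 | methyl (2Z,4R,6E,10E)-2-(bromomethyl)-4,12-bis(TBSO)-6-(TBDPSOCH2)-10-(PMBOCH2)dodeca-2,6,10-trienoate | COc1ccc(COC/C(CC/C=C(/CO[Si](c2ccccc2)(c2ccccc2)C(C)(C)C)C[C@@H](O[Si](C)(C)C(C)(C)C)/C=C(\CBr)C(=O)OC)=C/CO[Si](C)(C)C(C)(C)C)cc1 | intermediate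
22 | methyl (2Z,4R,6E,10E)-2-(bromomethyl)-4-(TBSO)-6-(TBDPSOCH2)-12-hydroxy-10-(PMBOCH2)dodeca-2,6,10-trienoate | COc1ccc(COC/C(CC/C=C(/CO[Si](c2ccccc2)(c2ccccc2)C(C)(C)C)C[C@@H](O[Si](C)(C)C(C)(C)C)/C=C(\CBr)C(=O)OC)=C/CO)cc1 | intermediate
23 | methyl (2Z,4R,6E,10E)-2-(bromomethyl)-4-(TBSO)-6-(TBDPSOCH2)-10-(PMBOCH2)-12-oxododeca-2,6,10-trienoate | COc1ccc(COC/C(CC/C=C(/CO[Si](c2ccccc2)(c2ccccc2)C(C)(C)C)C[C@@H](O[Si](C)(C)C(C)(C)C)/C=C(\CBr)C(=O)OC)=C/C=O)cc1 | intermediate
24 | methyl (1(10)E,4E,6S,7R,8R)-8-(TBSO)-14-(TBDPSO)-6-hydroxy-15-(PMBO)germacra-1(10),4,11(13)-trien-12-oate | C=C(C(=O)OC)[C@@H]1[C@@H](O)/C=C(/COCc2ccc(OC)cc2)CC/C=C(/CO[Si](c2ccccc2)(c2ccccc2)C(C)(C)C)C[C@H]1O[Si](C)(C)C(C)(C)C | intermediate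
25 | (1(10)E,4E,6S,7R,8R)-8-(TBSO)-14-(TBDPSO)-15-(PMBO)germacra-1(10),4,11(13)-trien-12,6-olide (trans-fused) | C=C1C(=O)O[C@H]2/C=C(/COCc3ccc(OC)cc3)CC/C=C(/CO[Si](c3ccccc3)(c3ccccc3)C(C)(C)C)C[C@@H](O[Si](C)(C)C(C)(C)C)[C@H]12 | intermediate
26 | (1(10)E,4E,6S,7R,8R)-8-(TBSO)-14-(TBDPSO)-6-hydroxy-15-(PMBO)germacra-1(10),4,11(13)-trien-12-oic acid | C=C(C(=O)O)[C@@H]1[C@@H](O)/C=C(/COCc2ccc(OC)cc2)CC/C=C(/CO[Si](c2ccccc2)(c2ccccc2)C(C)(C)C)C[C@H]1O[Si](C)(C)C(C)(C)C | intermediate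
27 | (1(10)E,4E,6R,7R,8R)-8-(TBSO)-14-(TBDPSO)-15-(PMBO)germacra-1(10),4,11(13)-trien-12,6-olide (cis-fused) | C=C1C(=O)O[C@@H]2/C=C(/COCc3ccc(OC)cc3)CC/C=C(/CO[Si](c3ccccc3)(c3ccccc3)C(C)(C)C)C[C@@H](O[Si](C)(C)C(C)(C)C)[C@H]12 | intermediate
28 | (1(10)E,4E,6R,7S,8R)-14-(TBDPSO)-8-hydroxy-15-(PMBO)germacra-1(10),4,11(13)-trien-12,6-olide | C=C1C(=O)O[C@@H]2/C=C(/COCc3ccc(OC)cc3)CC/C=C(/CO[Si](c3ccccc3)(c3ccccc3)C(C)(C)C)C[C@@H](O)[C@H]12 | intermediate
29 | 3-methylbutanoic anhydride | CC(C)CC(=O)OC(=O)CC(C)C | starting material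
30 | (1(10)E,4E,6R,7S,8R)-14-(TBDPSO)-8-(3-methylbutanoyloxy)-15-(PMBO)germacra-1(10),4,11(13)-trien-12,6-olide | C=C1C(=O)O[C@@H]2/C=C(/COCc3ccc(OC)cc3)CC/C=C(/CO[Si](c3ccccc3)(c3ccccc3)C(C)(C)C)C[C@@H](OC(=O)CC(C)C)[C@H]12 | intermediate
31 | (1(10)E,4E,6R,7S,8R)-14-hydroxy-8-(3-methylbutanoyloxy)-15-(PMBO)germacra-1(10),4,11(13)-trien-12,6-olide | C=C1C(=O)O[C@@H]2/C=C(/COCc3ccc(OC)cc3)CC/C=C(/CO)C[C@@H](OC(=O)CC(C)C)[C@H]12 | intermediate
32 | (1(10)E,4E,6R,7S,8R)-8-(3-methylbutanoyloxy)-14-oxo-15-(PMBO)germacra-1(10),4,11(13)-trien-12,6-olide | C=C1C(=O)O[C@@H]2/C=C(/COCc3ccc(OC)cc3)CC/C=C(/C=O)C[C@@H](OC(=O)CC(C)C)[C@H]12 | intermediate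
33 | (1(10)E,4E,6R,7S,8R)-15-hydroxy-8-(3-methylbutanoyloxy)-14-oxogermacra-1(10),4,11(13)-trien-12,6-olide | C=C1C(=O)O[C@@H]2/C=C(/CO)CC/C=C(/C=O)C[C@@H](OC(=O)CC(C)C)[C@H]12 | target

**Step count and risks**
Total step count: 23. Longest linear sequence: 22 steps (steps 2 to 23, from but-2-yne-1,4-diol); step 1 is the only side branch.

Steps most likely to fail:

1. Step 17 (ring closure with CrCl2). What may go wrong: oligomerisation instead of ten-membered ring closure, isomerisation of the enal before cyclisation, or weak facial control by C8 in the allylation. Fallback: the approach changes from the equilibrating allylchromium species to a non-equilibrating allylindium species with the opposite simple diastereoselection. It sets out from bromo enal 23. In powder in THF/H2O at high dilution should pass through the (Z)-allylindium reagent and a chair transition state to the 6,7-syn hydroxy ester methyl (1(10)E,4E,6R,7R,8R)-8-(TBSO)-14-(TBDPSO)-6-hydroxy-15-(PMBO)germacra-1(10),4,11(13)-trien-12-oate F1. In F1 the C6 oxygen already stands cis to C11, so TsOH in CH2Cl2 closes it at the acyl carbon directly to the cis-fused lactone 27, where the route is rejoined; step 18 is then not needed.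

2. Step 18 (inverting lactone closure). What may go wrong: re-closure of seco acid 26 to 25 at the acyl carbon before or during activation (retention), ionisation of the allylic oxyphosphonium ion with loss of configuration, or elimination to a diene. Fallback: the inversion is done intermolecularly and the ring is then closed at the acyl carbon. It sets out from hydroxy ester 24 (isolated when the TsOH treatment of step 17 is left out). Mitsunobu inversion with 4-nitrobenzoic acid (PPh3, DIAD, toluene) gives methyl (1(10)E,4E,6R,7R,8R)-8-(TBSO)-14-(TBDPSO)-6-(4-nitrobenzoyloxy)-15-(PMBO)germacra-1(10),4,11(13)-trien-12-oate F2. K2CO3 in MeOH at 0 °C removes the nitrobenzoate to the 6,7-syn hydroxy ester methyl (1(10)E,4E,6R,7R,8R)-8-(TBSO)-14-(TBDPSO)-6-hydroxy-15-(PMBO)germacra-1(10),4,11(13)-trien-12-oate F1, which lactonises with TsOH to 27, where the route is rejoined.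

3. Step 13 (Morita–Baylis–Hillman reaction). What may go wrong: very slow amine-catalysed addition to the hindered α-silyloxy aldehyde, with epimerisation at C8 or β-elimination of silanol during the long reaction time. Fallback: a stoichiometric vinylaluminium 1,2-addition replaces the amine catalysis. It sets out from aldehyde 18. The reagent methyl 2-(diisobutylalumanyl)acrylate F3 is made from methyl propiolate, iBu2AlH and N-methylmorpholine N-oxide in THF at 0 °C and added to 18 at −78 → 0 °C; this needs no amine base and gives the same allylic alcohol 20, where the route is rejoined.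

Further compounds
F1 | step 17 | methyl (1(10)E,4E,6R,7R,8R)-8-(TBSO)-14-(TBDPSO)-6-hydroxy-15-(PMBO)germacra-1(10),4,11(13)-trien-12-oate | C=C(C(=O)OC)[C@@H]1[C@H](O)/C=C(/COCc2ccc(OC)cc2)CC/C=C(/CO[Si](c2ccccc2)(c2ccccc2)C(C)(C)C)C[C@H]1O[Si](C)(C)C(C)(C)C
F2 | step 18 | methyl (1(10)E,4E,6R,7R,8R)-8-(TBSO)-14-(TBDPSO)-6-(4-nitrobenzoyloxy)-15-(PMBO)germacra-1(10),4,11(13)-trien-12-oate | C=C(C(=O)OC)[C@@H]1[C@H](OC(=O)c2ccc(cc2)[N+](=O)[O-])/C=C(/COCc2ccc(OC)cc2)CC/C=C(/CO[Si](c2ccccc2)(c2ccccc2)C(C)(C)C)C[C@H]1O[Si](C)(C)C(C)(C)C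
F3 | step 13 | methyl 2-(diisobutylalumanyl)acrylate | C=C(C(=O)OC)[Al](CC(C)C)CC(C)C
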